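Cuts: the ester C–O bond (linoleic acid 30 + diterpenol 29); the chain bond next to the ring (C8–C9 of the nonadienyl unit: ring sulfone 22 + C10 allylic bromide 25); then, inside the ring, the C4–C5 bond (ring atoms: C1 stereocentre, C2 methyl-bearing, C3, C4, C5, C6 gem-dimethyl).
Enabling feature: C2=C3–C4–C5 is a γ,δ-unsaturated array, so with a carboxyl on C5 the cyclohexene is the product of a [3,3] shift of an allylic ester whose oxygen sits on the methyl-bearing C2. C2 and C5 are joined through C1 and C6, which makes that ester the δ-lactone 13, a temporary ring whose helper carboxyl is removed in step 10.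
Forward: the acyclic C1–C6 bond is made by a first ester-enolate Claisen (step 2), the lactone is built in steps 3–8, the carbocycle closes in step 9, the carboxyl is excised in step 10, the side chain is joined in steps 16–17 and the ester is formed last.
Stereochemistry: the only stereocentre (C1, S) is relayed from the carbinol of ethyl (S)-3-hydroxybutanoate in a chelated dianion Claisen, and that carbinol is then oxidised away. C2 of the lactone forms as both epimers, which converge because C2 becomes sp2. The E,E-alkenes come from geranyl acetate and the Z,Z-diene from linoleic acid.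

Key step: step 9

Remark: compounds 1, 2, 23 and 30 are taken as commercial; ring atoms are numbered C1–C6 as above throughout.

Step 1
Reactants: 1 ethyl (3S)-3-hydroxybutanoate; 2 3-methylbut-2-en-1-ol (prenol)
Product: 3 3-methylbut-2-en-1-yl (3S)-3-hydroxybutanoate
Conditions: Ti(OiPr)4 (cat.), excess 2, 100 °C, ethanol distilled off
Reagents that add atoms: none
Why: Titanate-catalysed transesterification under neutral conditions exchanges ethanol for prenol without β-elimination or racemisation of the β-hydroxy ester, and removal of ethanol drives it.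

Step 2
Reactants: 3 3-methylbut-2-en-1-yl (3S)-3-hydroxybutanoate
Product: 5 (2S,3S)-3-hydroxy-2-(2-methylbut-3-en-2-yl)butanoic acid, via chelated dilithium dianion 4 (not isolated)
Conditions: LiN(iPr)2 (LDA, 2.3 equiv), THF, −78 °C, then 25–50 °C; aq. HCl
Reagents that add atoms: none
Why: Dianionic ester-enolate Claisen ([3,3]) rearrangement of a β-hydroxy ester: lithium chelation between alkoxide and enolate oxygens fixes the enolate geometry, and the prenyl group should be delivered through a chair transition state to the face opposite the carbinol methyl group, so the new centre forms anti to the hydroxyl (same sense as Fráter–Seebach alkylation) while the gem-dimethyl quaternary carbon is created.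

Step 3
Reactants: 5 (2S,3S)-3-hydroxy-2-(2-methylbut-3-en-2-yl)butanoic acid
Product: 6 (2R,3S)-2-(2-methylbut-3-en-2-yl)butane-1,3-diol
Conditions: LiAlH4, THF, 0 °C to reflux; aq. NaOH work-up
Reagents that add atoms: none
Why: Hydride reduction of the hindered carboxylate gives the primary alcohol without touching the isolated alkene or either stereocentre.

Step 4
Reactants: 6 (2R,3S)-2-(2-methylbut-3-en-2-yl)butane-1,3-diol
Product: 7 (2S,3R)-3-{[tert-butyl(diphenyl)silyl]oxymethyl}-4,4-dimethylhex-5-en-2-ol
Conditions: t-BuPh2SiCl (1.05 equiv), imidazole, CH2Cl2, 0 °C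
Reagents that add atoms: tert-butyl(chloro)diphenylsilane, CC(C)(C)[Si](Cl)(c1ccccc1)c1ccccc1
Why: Selective silylation: the bulky chlorosilane reacts with the primary hydroxyl much faster than with the hindered secondary one.

Step 5
Reactants: 7 (2S,3R)-3-{[tert-butyl(diphenyl)silyl]oxymethyl}-4,4-dimethylhex-5-en-2-ol
Product: 8 (3R)-3-{[tert-butyl(diphenyl)silyl]oxymethyl}-4,4-dimethylhex-5-en-2-one
Conditions: Dess–Martin periodinane, NaHCO3, CH2Cl2, rt
Reagents that add atoms: none
Why: Dess–Martin oxidation under buffered, non-basic conditions erases the relay carbinol and should leave the α-centre of the β-silyloxy ketone unenolised.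

Step 6
Reactants: 8 (3R)-3-{[tert-butyl(diphenyl)silyl]oxymethyl}-4,4-dimethylhex-5-en-2-one
Product: 10 (3R)-3-{[tert-butyl(diphenyl)silyl]oxymethyl}-6-hydroxy-4,4-dimethylhexan-2-one, via B-alkyl-9-BBN adduct 9 (not isolated)
Conditions: 9-BBN (9-borabicyclo[3.3.1]nonane), THF, 0 °C to rt; then aq. NaOAc, 30% H2O2, 0 °C to rt
Reagents that add atoms: hydrogen peroxide, OO
Why: Anti-Markovnikov hydroboration–oxidation: 9-BBN places boron on the terminal vinyl carbon (reinforced by the neighbouring quaternary carbon) faster than it reduces the hindered ketone, and acetate-buffered peroxide avoids base-induced epimerisation or β-elimination.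

Step 7
Reactants: 10 (3R)-3-{[tert-butyl(diphenyl)silyl]oxymethyl}-6-hydroxy-4,4-dimethylhexan-2-one
Product: 11 (4R)-4-{[tert-butyl(diphenyl)silyl]oxymethyl}-3,5,5-trimethylhept-1-ene-3,7-diol (both C3 epimers)
Conditions: CH2=CHMgBr (3.5 equiv), anhydrous CeCl3, THF, −78 to 0 °C; aq. NH4Cl
Reagents that add atoms: vinylmagnesium bromide, C=C[Mg]Br
Why: Organocerium (Imamoto-type) 1,2-addition of the weakly basic vinyl nucleophile to the hindered, enolisable ketone after one equivalent has deprotonated the hydroxyl; the configuration of the new tertiary carbinol is irrelevant because this carbon becomes sp2 in step 9.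

Step 8
Reactants: 11 (4R)-4-{[tert-butyl(diphenyl)silyl]oxymethyl}-3,5,5-trimethylhept-1-ene-3,7-diol
Product: 13 (5R)-5-{[tert-butyl(diphenyl)silyl]oxymethyl}-6-ethenyl-4,4,6-trimethyloxan-2-one (both C6 epimers), via lactol 12 (not isolated)
Conditions: TEMPO (cat.), PhI(OAc)2, CH2Cl2, rt
Reagents that add atoms: none
Why: TEMPO/PhI(OAc)2 oxidative lactonisation: the primary alcohol is oxidised to the aldehyde, trapped by the tertiary hydroxyl as the six-membered lactol and oxidised on to the δ-lactone, the tertiary allylic alcohol and vinyl group being inert to the oxoammonium oxidant.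

Step 9
Reactants: 13 (5R)-5-{[tert-butyl(diphenyl)silyl]oxymethyl}-6-ethenyl-4,4,6-trimethyloxan-2-one
Product: 16 (3R)-3-{[tert-butyl(diphenyl)silyl]oxymethyl}-2,2,4-trimethylcyclohex-4-ene-1-carboxylic acid (C1 epimers), via silyl ketene acetal 14 (not isolated), via trimethylsilyl ester 15 (not isolated)
Conditions: LiN(iPr)2 (LDA), THF, −78 °C; Me3SiCl/Et3N, −78 °C to rt; toluene, 110 °C; then 1 M HCl, THF
Reagents that add atoms: none
Why: Deprotonation of the only α-CH2 of the lactone (C5) and O-silylation give the cyclic silyl ketene acetal 14, in which the O–C(OSi)=C5 unit and the vinyl group on C2 are held across the ring by the C6–C1 bridge; heating brings about a concerted suprafacial [3,3]-sigmatropic (Ireland–Claisen) shift that forms the C4–C5 σ-bond, breaks the tertiary allylic C2–O bond and moves the double bond to C2=C3. The closest known reaction type is the Ireland–Claisen ring contraction of 6-vinyl-δ-lactone silyl ketene acetals to cyclohex-3-ene-1-carboxylic acids. The carbocycle closes through a six-centre transition state that the lactone ring forces into a boat-like, bridged geometry with the vinyl group pseudo-axial; the net change is excision of the O–C(=O) unit from the ring and insertion of the two vinyl carbons, the new double bond being necessarily cis and endocyclic. The only new stereocentre is the carboxyl-bearing C5, set relative to C1 by the boat geometry and of no consequence because it is erased in step 10, while C1 takes no part in the bond changes and keeps its configuration. The step needs (a) regioselective enolisation, secured because C5 carries the only α-hydrogens, (b) a single position for the ring double bond, secured by the allylic transposition inherent in the [3,3] shift, and (c) stereoconvergence, secured because C2 becomes sp2 so that both C2 epimers of 13 should give the same acid.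

Step 10
Reactants: 16 (3R)-3-{[tert-butyl(diphenyl)silyl]oxymethyl}-2,2,4-trimethylcyclohex-4-ene-1-carboxylic acid
Product: 19 tert-butyl(diphenyl){[(1S)-2,6,6-trimethylcyclohex-2-en-1-yl]methoxy}silane, via acid chloride 17 (not isolated), via Barton ester 18 (not isolated)
Conditions: (COCl)2, DMF (cat.), CH2Cl2, 0 °C to rt; then sodium 2-thioxopyridin-1(2H)-olate, DMAP (cat.), t-BuSH, toluene, 80 °C, tungsten lamp
Reagents that add atoms: none
Why: Barton reductive decarboxylation: the thiohydroxamate ester fragments to the secondary C5 radical, which should abstract hydrogen from tert-butyl thiol faster than it undergoes the reversible 3-exo closure onto the ring alkene, so the helper carboxyl leaves tracelessly and C5 becomes CH2.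

Step 11
Reactants: 19 tert-butyl(diphenyl){[(1S)-2,6,6-trimethylcyclohex-2-en-1-yl]methoxy}silane
Product: 20 [(1S)-2,6,6-trimethylcyclohex-2-en-1-yl]methanol ((S)-α-cyclogeraniol)
Conditions: Bu4NF, THF, rt to 40 °C
Reagents that add atoms: none
Why: Fluoride-mediated desilylation frees the primary alcohol without affecting the alkene or the stereocentre.

Step 12
Reactants: 20 [(1S)-2,6,6-trimethylcyclohex-2-en-1-yl]methanol
Product: 21 phenyl {[(1S)-2,6,6-trimethylcyclohex-2-en-1-yl]methyl} sulfide
Conditions: PhSSPh, PBu3, pyridine, rt to 60 °C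
Reagents that add atoms: diphenyl disulfide, c1ccccc1SSc1ccccc1
Why: Hata reaction (disulfide–phosphine redox condensation): the alkoxyphosphonium salt of the hindered primary alcohol is displaced by thiophenolate in an SN2 step that does not involve the adjacent stereocentre.

Step 13
Reactants: 21 phenyl {[(1S)-2,6,6-trimethylcyclohex-2-en-1-yl]methyl} sulfide
Product: 22 {[(1S)-2,6,6-trimethylcyclohex-2-en-1-yl]methyl}sulfonylbenzene
Conditions: (NH4)6Mo7O24·4H2O (cat.), 30% H2O2, EtOH, 0 °C to rt
Reagents that add atoms: hydrogen peroxide, OO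
Why: Molybdate-catalysed peroxide oxidation of sulfide to sulfone is chemoselective because sulfur is far more nucleophilic towards the peroxomolybdate than the trisubstituted ring alkene.

Step 14
Reactants: 23 (2E)-3,7-dimethylocta-2,6-dien-1-yl acetate (geranyl acetate)
Product: 24 (2E,6E)-8-hydroxy-3,7-dimethylocta-2,6-dien-1-yl acetate
Conditions: SeO2 (cat.), t-BuOOH (70% aq.), salicylic acid (cat.), CH2Cl2, rt
Reagents that add atoms: tert-butyl hydroperoxide, CC(C)(C)OO (terminal oxidant; the oxygen is delivered through selenium dioxide, O=[Se]=O)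
Why: Sharpless catalytic SeO2 allylic oxidation (ene reaction, then [2,3]-shift) hydroxylates the (E)-methyl group of the distal trisubstituted alkene, the 2,3-alkene being deactivated by the allylic acetate, and the E geometry follows from the cyclic transition states.

Step 15
Reactants: 24 (2E,6E)-8-hydroxy-3,7-dimethylocta-2,6-dien-1-yl acetate
Product: 25 (2E,6E)-8-bromo-3,7-dimethylocta-2,6-dien-1-yl acetate
Conditions: PBr3, Et2O, −10 to 0 °C
Reagents that add atoms: phosphorus tribromide, BrP(Br)Br
Why: Low-temperature bromination of the primary allylic alcohol by direct SN2 displacement should proceed without allylic transposition or E/Z isomerisation.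

Step 16
Reactants: 22 {[(1S)-2,6,6-trimethylcyclohex-2-en-1-yl]methyl}sulfonylbenzene; 25 (2E,6E)-8-bromo-3,7-dimethylocta-2,6-dien-1-yl acetate
Product: 27 (2E,6E)-3,7-dimethyl-9-(phenylsulfonyl)-9-[(1S)-2,6,6-trimethylcyclohex-2-en-1-yl]nona-2,6-dien-1-yl acetate (both C9 epimers), via lithiated sulfone 26 (not isolated)
Conditions: n-BuLi, THF/DMPU, −78 °C; then 25, −78 to −30 °C
Reagents that add atoms: none
Why: Alkylation of an α-sulfonyl carbanion (Julia-type fragment coupling): the lithiated sulfone should attack the primary allylic bromide at its α-carbon at −78 °C much faster than it reacts with the acetate, joining ring and chain with the E,E geometry intact; the sulfonyl-bearing centre is erased in step 17.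

Step 17
Reactants: 27 (2E,6E)-3,7-dimethyl-9-(phenylsulfonyl)-9-[(1S)-2,6,6-trimethylcyclohex-2-en-1-yl]nona-2,6-dien-1-yl acetate
Product: 29 (2E,6E)-3,7-dimethyl-9-[(1S)-2,6,6-trimethylcyclohex-2-en-1-yl]nona-2,6-dien-1-ol, via desulfonylated acetate 28 (not isolated)
Conditions: 6% Na(Hg), Na2HPO4, MeOH/THF, −20 to 0 °C; then K2CO3, MeOH, rt
Reagents that add atoms: none
Why: Reductive desulfonylation by electron transfer from buffered sodium amalgam cleaves the alkyl C–S bond without reducing the isolated trisubstituted alkenes or the allylic C–O bond, and carbonate methanolysis then removes the acetate.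

Step 18
Reactants: 29 (2E,6E)-3,7-dimethyl-9-[(1S)-2,6,6-trimethylcyclohex-2-en-1-yl]nona-2,6-dien-1-ol; 30 (9Z,12Z)-octadeca-9,12-dienoic acid (linoleic acid)
Product: 31 (2E,6E)-3,7-dimethyl-9-[(1S)-2,6,6-trimethylcyclohex-2-en-1-yl]nona-2,6-dien-1-yl (9Z,12Z)-octadeca-9,12-dienoate
Conditions: EDC·HCl, DMAP, CH2Cl2, 0 °C to rt
Reagents that add atoms: none
Why: Steglich-type carbodiimide esterification acylates the primary allylic alcohol under neutral conditions that should leave the skipped Z,Z-diene and the trisubstituted alkenes unisomerised.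

Compound list
1 | ethyl (3S)-3-hydroxybutanoate | C[C@H](O)CC(=O)OCC | starting material
2 | 3-methylbut-2-en-1-ol | CC(C)=CCO | starting material
3 | 3-methylbut-2-en-1-yl (3S)-3-hydroxybutanoate | C[C@H](O)CC(=O)OCC=C(C)C | intermediate
4 | chelated dilithium enolate–alkoxide of 3 | [Li+].[Li+].C[C@H]([O-])/C=C(\[O-])OCC=C(C)C | intermediate
5 | (2S,3S)-3-hydroxy-2-(2-methylbut-3-en-2-yl)butanoic acid | C[C@H](O)[C@@H](C(=O)O)C(C)(C)C=C | intermediate
6 | (2R,3S)-2-(2-methylbut-3-en-2-yl)butane-1,3-diol | C[C@H](O)[C@@H](CO)C(C)(C)C=C | intermediate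
7 | (2S,3R)-3-{[tert-butyl(diphenyl)silyl]oxymethyl}-4,4-dimethylhex-5-en-2-ol | C[C@H](O)[C@@H](CO[Si](c1ccccc1)(c1ccccc1)C(C)(C)C)C(C)(C)C=C | intermediate
8 | (3R)-3-{[tert-butyl(diphenyl)silyl]oxymethyl}-4,4-dimethylhex-5-en-2-one | CC(=O)[C@@H](CO[Si](c1ccccc1)(c1ccccc1)C(C)(C)C)C(C)(C)C=C | intermediate
9 | B-alkyl-9-borabicyclo[3.3.1]nonane adduct of 8 | CC(=O)[C@@H](CO[Si](c1ccccc1)(c1ccccc1)C(C)(C)C)C(C)(C)CCB1C2CCCC1CCC2 | intermediate
10 | (3R)-3-{[tert-butyl(diphenyl)silyl]oxymethyl}-6-hydroxy-4,4-dimethylhexan-2-one | CC(=O)[C@@H](CO[Si](c1ccccc1)(c1ccccc1)C(C)(C)C)C(C)(C)CCO | intermediate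
11 | (4R)-4-{[tert-butyl(diphenyl)silyl]oxymethyl}-3,5,5-trimethylhept-1-ene-3,7-diol, both C3 epimers | C=CC(C)(O)[C@@H](CO[Si](c1ccccc1)(c1ccccc1)C(C)(C)C)C(C)(C)CCO | intermediate
12 | (5R)-5-{[tert-butyl(diphenyl)silyl]oxymethyl}-6-ethenyl-4,4,6-trimethyloxan-2-ol (lactol) | OC1CC(C)(C)[C@H](CO[Si](c2ccccc2)(c2ccccc2)C(C)(C)C)C(C)(C=C)O1 | intermediate
13 | (5R)-5-{[tert-butyl(diphenyl)silyl]oxymethyl}-6-ethenyl-4,4,6-trimethyloxan-2-one, both C6 epimers | O=C1CC(C)(C)[C@H](CO[Si](c2ccccc2)(c2ccccc2)C(C)(C)C)C(C)(C=C)O1 | intermediate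
14 | trimethylsilyl ketene acetal of 13 | C[Si](C)(C)OC1=CC(C)(C)[C@H](CO[Si](c2ccccc2)(c2ccccc2)C(C)(C)C)C(C)(C=C)O1 | intermediate
15 | trimethylsilyl ester of 16 | C[Si](C)(C)OC(=O)C1CC=C(C)[C@@H](CO[Si](c2ccccc2)(c2ccccc2)C(C)(C)C)C1(C)C | intermediate
16 | (3R)-3-{[tert-butyl(diphenyl)silyl]oxymethyl}-2,2,4-trimethylcyclohex-4-ene-1-carboxylic acid, C1 epimers | OC(=O)C1CC=C(C)[C@@H](CO[Si](c2ccccc2)(c2ccccc2)C(C)(C)C)C1(C)C | intermediate
17 | acid chloride of 16 | ClC(=O)C1CC=C(C)[C@@H](CO[Si](c2ccccc2)(c2ccccc2)C(C)(C)C)C1(C)C | intermediate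
18 | 2-thioxopyridin-1(2H)-yl ester of 16 (Barton ester) | S=c1ccccn1OC(=O)C1CC=C(C)[C@@H](CO[Si](c2ccccc2)(c2ccccc2)C(C)(C)C)C1(C)C | intermediate
19 | tert-butyl(diphenyl){[(1S)-2,6,6-trimethylcyclohex-2-en-1-yl]methoxy}silane | CC(C)(C)[Si](c1ccccc1)(c1ccccc1)OC[C@@H]1C(C)=CCCC1(C)C | intermediate
20 | [(1S)-2,6,6-trimethylcyclohex-2-en-1-yl]methanol | OC[C@@H]1C(C)=CCCC1(C)C | intermediate
21 | phenyl {[(1S)-2,6,6-trimethylcyclohex-2-en-1-yl]methyl} sulfide | c1ccccc1SC[C@@H]1C(C)=CCCC1(C)C | intermediate
22 | {[(1S)-2,6,6-trimethylcyclohex-2-en-1-yl]methyl}sulfonylbenzene | O=S(=O)(c1ccccc1)C[C@@H]1C(C)=CCCC1(C)C | intermediate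
23 | (2E)-3,7-dimethylocta-2,6-dien-1-yl acetate | CC(C)=CCC/C(C)=C/COC(C)=O | starting material
24 | (2E,6E)-8-hydroxy-3,7-dimethylocta-2,6-dien-1-yl acetate | OC/C(C)=C/CC/C(C)=C/COC(C)=O | intermediate
25 | (2E,6E)-8-bromo-3,7-dimethylocta-2,6-dien-1-yl acetate | BrC/C(C)=C/CC/C(C)=C/COC(C)=O | intermediate
26 | α-lithio derivative of sulfone 22 | [Li+].O=S(=O)(c1ccccc1)[CH-][C@@H]1C(C)=CCCC1(C)C | intermediate
27 | (2E,6E)-3,7-dimethyl-9-(phenylsulfonyl)-9-[(1S)-2,6,6-trimethylcyclohex-2-en-1-yl]nona-2,6-dien-1-yl acetate, both C9 epimers | CC(=O)OC/C=C(\C)CC/C=C(\C)CC(S(=O)(=O)c1ccccc1)[C@@H]1C(C)=CCCC1(C)C | intermediate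
28 | (2E,6E)-3,7-dimethyl-9-[(1S)-2,6,6-trimethylcyclohex-2-en-1-yl]nona-2,6-dien-1-yl acetate | CC(=O)OC/C=C(\C)CC/C=C(\C)CC[C@@H]1C(C)=CCCC1(C)C | intermediate
29 | (2E,6E)-3,7-dimethyl-9-[(1S)-2,6,6-trimethylcyclohex-2-en-1-yl]nona-2,6-dien-1-ol | OC/C=C(\C)CC/C=C(\C)CC[C@@H]1C(C)=CCCC1(C)C | intermediate
30 | (9Z,12Z)-octadeca-9,12-dienoic acid | CCCCC/C=C\C/C=C\CCCCCCCC(=O)O | starting material
31 | (2E,6E)-3,7-dimethyl-9-[(1S)-2,6,6-trimethylcyclohex-2-en-1-yl]nona-2,6-dien-1-yl (9Z,12Z)-octadeca-9,12-dienoate | CCCCC/C=C\C/C=C\CCCCCCCC(=O)OC/C=C(\C)CC/C=C(\C)CC[C@@H]1C(C)=CCCC1(C)C | target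

Total steps: 18. Longest linear sequence: 16 (steps 1–13 and 16–18).

Steps most likely to fail

Step 9. What may go wrong: incomplete or unselective enolisation and silylation of the hindered lactone, or loss of the labile silyl ketene acetal (C-silylation, ketene-type ring opening) before the strained boat transition state is reached. The fallback sets out from 13 and comes back at 16, using a neutral thermal Claisen of an allyl vinyl ether instead of an ester enolate. Lactone 13 is reduced with iBu2AlH at −78 °C to lactol 12, which is dehydrated (MeSO2Cl, Et3N) to the cyclic enol ether tert-butyl{[(3R)-2-ethenyl-2,4,4-trimethyl-3,4-dihydro-2H-pyran-3-yl]methoxy}diphenylsilane F1. Heating F1 in toluene at about 200 °C in a sealed vessel should bring about the known ring-contracting Claisen rearrangement of 2-vinyl-3,4-dihydro-2H-pyrans, again forming the C4–C5 bond and giving (3R)-3-{[tert-butyl(diphenyl)silyl]oxymethyl}-2,2,4-trimethylcyclohex-4-ene-1-carbaldehyde F2. Oxidation of F2 with NaClO2, NaH2PO4 and 2-methylbut-2-ene gives acid 16.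

Step 2. What may go wrong: poor facial selectivity in the dianion rearrangement, or fragmentation of the lithium enolate (loss of prenyl alkoxide) competing with the slow shift that builds the quaternary carbon. The fallback sets out from 2 and comes back at 8, setting C1 with a chiral auxiliary instead of by relay from the carbinol. Johnson–Claisen rearrangement of 2 with triethyl orthoacetate (propionic acid cat., 140 °C) gives ethyl 3,3-dimethylpent-4-enoate F3, and saponification with LiOH gives 3,3-dimethylpent-4-enoic acid F4. Acylation of (4S)-4-benzyl-1,3-oxazolidin-2-one through the pivaloyl mixed anhydride (Et3N, LiCl) gives (4S)-4-benzyl-3-(3,3-dimethylpent-4-enoyl)-1,3-oxazolidin-2-one F5. An Evans syn-aldol reaction (Bu2BOTf, iPr2NEt, acetaldehyde) should give (4S)-4-benzyl-3-[(2S,3R)-3-hydroxy-2-(2-methylbut-3-en-2-yl)butanoyl]-1,3-oxazolidin-2-one F6, the auxiliary fixing the α-carbon in the configuration needed for C1. LiBH4 removes the auxiliary to give (2R,3R)-2-(2-methylbut-3-en-2-yl)butane-1,3-diol F7, the carbinol epimer of 6. Selective silylation (t-BuPh2SiCl, imidazole) gives (2R,3R)-3-{[tert-butyl(diphenyl)silyl]oxymethyl}-4,4-dimethylhex-5-en-2-ol F8, and Dess–Martin oxidation of F8 removes the epimeric carbinol and gives ketone 8.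

Step 16. What may go wrong: slow alkylation of the hindered carbanion, with proton or acyl transfer at the acetate or elimination of the allylic bromide competing. The fallback sets out from 20 and comes back at 28, making the same C–C bond by copper-catalysed Grignard coupling instead of sulfone alkylation. Alcohol 20 is converted (CBr4, PPh3) into (6S)-6-(bromomethyl)-1,5,5-trimethylcyclohex-1-ene F9, and Mg in THF gives {[(1S)-2,6,6-trimethylcyclohex-2-en-1-yl]methyl}magnesium bromide F10. Coupling of F10 with bromide 25 (Li2CuCl4 cat., THF/N-methylpyrrolidone, 0 °C) should be ester-tolerant and occur at the primary allylic carbon, because attack at the other allyl terminus would have to build a quaternary carbon. It gives acetate 28, which is methanolysed to 29 as in step 17, so steps 12, 13 and 16 are bypassed.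

Further compounds
F1 | step 9 | tert-butyl{[(3R)-2-ethenyl-2,4,4-trimethyl-3,4-dihydro-2H-pyran-3-yl]methoxy}diphenylsilane (both C2 epimers) | C1=CC(C)(C)[C@H](CO[Si](c2ccccc2)(c2ccccc2)C(C)(C)C)C(C)(C=C)O1
F2 | step 9 | (3R)-3-{[tert-butyl(diphenyl)silyl]oxymethyl}-2,2,4-trimethylcyclohex-4-ene-1-carbaldehyde (C1 epimers) | CC(C)(C)[Si](c1ccccc1)(c1ccccc1)OC[C@@H]1C(C)=CCC(C=O)C1(C)C
F3 | step 2 | ethyl 3,3-dimethylpent-4-enoate | CCOC(=O)CC(C)(C)C=C
F4 | step 2 | 3,3-dimethylpent-4-enoic acid | OC(=O)CC(C)(C)C=C
F5 | step 2 | (4S)-4-benzyl-3-(3,3-dimethylpent-4-enoyl)-1,3-oxazolidin-2-one | O=C(CC(C)(C)C=C)N1[C@@H](Cc2ccccc2)COC1=O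
F6 | step 2 | (4S)-4-benzyl-3-[(2S,3R)-3-hydroxy-2-(2-methylbut-3-en-2-yl)butanoyl]-1,3-oxazolidin-2-one | C[C@@H](O)[C@@H](C(=O)N1[C@@H](Cc2ccccc2)COC1=O)C(C)(C)C=C
F7 | step 2 | (2R,3R)-2-(2-methylbut-3-en-2-yl)butane-1,3-diol | C[C@@H](O)[C@@H](CO)C(C)(C)C=C
F8 | step 2 | (2R,3R)-3-{[tert-butyl(diphenyl)silyl]oxymethyl}-4,4-dimethylhex-5-en-2-ol | C[C@@H](O)[C@@H](CO[Si](c1ccccc1)(c1ccccc1)C(C)(C)C)C(C)(C)C=C
F9 | step 16 | (6S)-6-(bromomethyl)-1,5,5-trimethylcyclohex-1-ene | BrC[C@@H]1C(C)=CCCC1(C)C
F10 | step 16 | {[(1S)-2,6,6-trimethylcyclohex-2-en-1-yl]methyl}magnesium bromide | Br[Mg]C[C@@H]1C(C)=CCCC1(C)C
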